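Compare the two earlier flasks: north-west holds 11.3 times the free catalyst of south, and at 6.00 h it shows 10.6 times the product.

| setting | south | north-west | beta | gamma | alpha |
|---|---|---|---|---|---|
| substrate | 16 mM | 16 mM | 16 mM | 16 mM | 16 mM |
| partner | 28.8 mM (fed, over 25 min) | 28.8 mM (fed, over 25 min) | 28.8 mM (fed, over 25 min) | 28.8 mM (fed, over 25 min) | 28.8 mM (fed, over 25 min) |
| free catalyst | 0.0084 mM | 0.095 mM | 0.015 mM | 0.050 mM | 0.15 mM |
| remark | run made earlier; the fed solution adds 0.25 times the starting volume | run made earlier; the fed solution adds 0.25 times the starting volume | the fed solution adds 0.25 times the starting volume | the fed solution adds 0.25 times the starting volume | the fed solution adds 0.25 times the starting volume |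
| time |  |  | 12 h | 12 h | 12 h |

| run | time / h | product / % | substrate / % |
|---|---|---|---|
| south | 0.833 | 0 | 99 |
| south | 2.00 | 4 | 96 |
| south | 4.00 | 7 | 94 |
| south | 6.00 | 9 | 91 |
| north-west | 0.833 | 14 | 87 |
| north-west | 2.00 | 37 | 62 |
| north-west | 4.00 | 69 | 30 |
| north-west | 6.00 | 95 | 9 |

(readings scatter by 1.5 percentage points)

* [product] at the end for beta, gamma, alpha, in this order
* how the row runs (falls, then rises / hardly changes / rises all the way / rises, then falls / falls all the way)

- charges are per starting volume, the dose included; the dosed solution carries all of it
- the numbers in the tables scatter by 1.5 percentage points (one standard deviation)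
- "hardly changes" means that all values lie within two and a half points (for a concentration: within two and a half percent of the largest)

1. Take the bench rule these two ratios suggest: multiply catalyst by hours, and call the result catalyst-hours. At these same charges of substrate and partner, equal catalyst-hours should turn equal fractions of the charge.

2. Read the whole-charge dose, the catalyst-hours that would turn the whole substrate charge on a straight line. North-west at its last reading gives 0.600 mM·h.

3. Test the dose on a reading that has played no part so far, south at 4.00 h. Its 0.0336 mM·h gives 5.60% of the charge, and the reading is 7%.

4. Divide the catalyst-hours of each new flask by the dose. Beta gets 0.300, gamma 1.00 and alpha 3.00 of a whole charge.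

5. Now find the border by writing the substrate balance. In north-west at 4.00 h, product and substrate add up to 99.0% of the charge. Partner is charged at 1.80 times the substrate, so take substrate as the limiting reagent. The product fraction then stops at one, and the rule ends where the ratio in step 4 reaches one. Gamma stands on that border and alpha lies past it.

6. Convert to concentration. The feed spreads the charge over 1.25 volumes, so the whole charge reads 12.8 mM. My own reckoning is 3.84 mM for beta and that ceiling for alpha, with gamma at the ceiling or just under it.

7. The forecast says 4.2 mM, 11.9 mM and 12.8 mM, and that the row rises all the way, on the ground that “conversion depends on catalyst × time”. It stands above my figure for beta and below my ceiling for gamma.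

8. The flasks give 4.19 mM, 11.9 mM and 12.8 mM, and the row rises all the way.

    substrate + free catalyst → catalyst intermediate A (k = 30500 M⁻¹ h⁻¹)
    partner + catalyst intermediate A ⇌ catalyst intermediate B (K = 140 M⁻¹, k = 1.83 × 10⁵ M⁻¹ h⁻¹)
    catalyst intermediate B → catalyst intermediate C (k = 99.7 h⁻¹)
    catalyst intermediate C → free catalyst + product (k = 70.3 h⁻¹)
    catalyst intermediate A → spent catalyst (k = 0.127 h⁻¹)

9. Hold the dose against the flasks: beta's 30.0% stands beside 32.7% of the charge as product at 12.0 h, and gamma's 100% beside 92.7%. In beta, the half-life of substrate by the making of catalyst intermediate A is 21 h at 5.66 h, which is 13.8 times the 1.5 h found with the other concentrations held at their charge. At 6.00 h, beta holds 9.07% of its catalyst as free catalyst.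

The earlier runs and the new flask come from a simulation for substances that don't exist, noise included.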